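0.310 mM of free catalyst is what I expect to work in this flask. I call this the working catalyst, meaning the catalyst charge minus the stray impurity charge, and the zero of its scale is where the two charges are equal.

in all of them: starting material 38 mM; stray impurity 0.64 mM
- red: protic impurity 7.6 mM; free catalyst 1.3 mM; run made earlier
- blue: protic impurity 7.6 mM; free catalyst 2.1 mM; run made earlier
- flask: protic impurity 7.60 mM; free catalyst 0.95 mM; time 20 min

| run | time / min | target / % |
|---|---|---|
| red | 4.00 | 12 |
| red | 8.00 | 20 |
| red | 12.0 | 27 |
| red | 15.0 | 30 |
| red | 20.0 | 32 |
| red | 25.0 | 36 |
| blue | 2.00 | 14 |
| blue | 3.00 | 21 |
| blue | 5.00 | 29 |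
| blue | 8.00 | 40 |
| blue | 15.0 | 51 |
| blue | 25.0 | 57 |

(each reading ± 1.5 percentage points)

1. why nothing more happens at 20 min, or that something still does (no working catalyst is left / all of the starting material has reacted / forward and back rates have come level / it is still moving)
2. the target standing at 20 min, as a percentage of the starting material charged

I can solve two extreme flasks in my head, both scaled from the red reading of 32% at 20.0 min. If the stray impurity does nothing, target follows the charge and this flask reaches 23.4%. If the stray impurity removes its equal of catalyst, a titration, target follows working catalyst, which is 0.660 mM in red, and this flask reaches 15.0%.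

The readings choose between them. At 8.00 min, blue reads 2.00 times red, with a scatter of 1.5 percentage points on each reading, while the charges give 1.62 and the working catalysts, with 1.46 mM in blue, give 2.21. So I stand near the low end. I go a little above it, because blue reads less target per working catalyst than red.

Red's readings still rise by 6 points between 15.0 min and 25.0 min, a span as long as the second half of this flask's time. With half of red's working catalyst, that scales to 2.8 points, so I call this flask still moving.

The forecast says it is still moving and 17%, above my low end, on the ground that “The initial rates scale with catalyst minus stray impurity”.

The flask gives it is still moving and 17.6%.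

    starting material + free catalyst → catalyst intermediate A (k = 1.90 M⁻¹ s⁻¹)
    catalyst intermediate A → catalyst intermediate B (k = 1.60 s⁻¹)
    catalyst intermediate B ⇌ free catalyst + target (K = 0.410 M, k = 0.100 s⁻¹)
    starting material + protic impurity → quenched substrate (k = 1.60 M⁻¹ s⁻¹)
    free catalyst → spent catalyst A (k = 0.00180 s⁻¹)
    free catalyst + stray impurity → spent catalyst B (k = 440 M⁻¹ s⁻¹)

At the start of this flask, starting material takes free catalyst at 0.26 of the rate at which stray impurity takes it. By 2.00 min the stray impurity stands at 0% of its charge and spent catalyst B at 67.4% of the catalyst, the 67.4% that the charges give, which leaves 0.310 mM of the charge in the other forms, spent catalyst A among them. A neighbour flask charged with 0.57 mM has a working catalyst of −0.0700 mM, below zero, and after 20.0 min it holds 0% free catalyst, 12% of its stray impurity and 0.807% target.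

(The numbers in the tables come from a simulation from invented constants, noise included.)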